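Numbering (carotenoid): C1'–C6' is the 3',6'-dihydroxycyclohexene ring, C7'…C15'/C15…C7 is the chain, and C1–C6 is the hydroxycyclohexene ring on the C7≡C8 alkyne.
Cuts: O–Si at C3. Then C10'–C11' together with C9'–CH3 in one operation, giving a C13 enyne diol and a C26 iodide. Then C11=C12 (Wittig), C11'=C12' (Takai), C6–C7 (Sonogashira), C7'=C8' (Wittig), C3'–O (Pd) and C5'/C6'–O (epoxidation).
Enabling feature: C10'H is the unsubstituted end of the E-trisubstituted alkene C9'(CH3)=C10'H, which is attached through E-C7'=C8' to the quaternary carbinol C6' of ring C1'–C6'. A methyl-branched alkenyl terminus of this kind is what syn-methylalumination of a terminal alkyne C9'≡C10'H delivers, already metalated at C10' for sp2–sp2 coupling to the E-iodoalkene carbon C11'.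
Forward: both carbocycles are bought (safranal, actinol). Only a temporary oxirane (C5'–O–C6') is made and then opened. The chain is joined in the order C6–C7, C11=C12 (onto a C11 iodotetraenal made from the C10 dialdehyde), then C10'–C11'.
Stereochemistry: C3 comes from (4R,6R)-actinol. C6' comes from Sharpless epoxidation with L-(+)-tartrate. C3' is relayed from C6' by double-inversion Pd allylation (cis). Alkene geometry comes from the purchased E-enynol and E,E,E-dialdehyde, E-selective olefinations, syn-carbometalation and stereoretentive coupling.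

Key step: step 14

Assumption: compounds 1, 6, 10, 12 and 16 are taken as purchasable, and all polyenes are handled under argon with exclusion of light and acid.

Step 1
Reactants: 1 safranal
Product: 2 (2,6,6-trimethylcyclohexa-1,3-dien-1-yl)methanol
Conditions: NaBH4, MeOH, 0 °C
Reagents that add atoms: none
Why: 1,2-hydride reduction of the hindered dienal gives the dienyl carbinol that serves as directing handle for the epoxidation, and no stereocentre is formed.

Step 2
Reactants: 2 (2,6,6-trimethylcyclohexa-1,3-dien-1-yl)methanol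
Product: 3 [(1S,6S)-2,2,6-trimethyl-7-oxabicyclo[4.1.0]hept-4-en-1-yl]methanol
Conditions: Ti(OiPr)4 (cat.), L-(+)-diethyl tartrate (cat.), t-BuOOH (decane), 4 Å MS, CH2Cl2, −20 °C; non-acidic work-up
Reagents that add atoms: tert-butyl hydroperoxide CC(C)(C)OO
Why: Sharpless asymmetric epoxidation is directed by the allylic hydroxyl to the tetrasubstituted C5'=C6' alkene only, and the L-(+)-tartrate catalyst delivers oxygen in the sense that makes the carbinol-bearing oxirane carbon S (the sense found for other 3,3-disubstituted allylic alcohols with a Z-methyl group), which sets C6' and, transiently, C5'.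

Step 3
Reactants: 3 [(1S,6S)-2,2,6-trimethyl-7-oxabicyclo[4.1.0]hept-4-en-1-yl]methanol
Product: 4 (1S,4R)-4-hydroxy-4-(hydroxymethyl)-3,5,5-trimethylcyclohex-2-en-1-yl acetate
Conditions: Pd(PPh3)4 (cat.), AcOH, THF, 0 °C
Reagents that add atoms: acetic acid CC(=O)O
Why: In this Tsuji–Trost-type 1,4-opening of a vinyl oxirane, Pd(0) ionises the allylic tertiary C5'–O bond with inversion and acetate attacks the unhindered C3' end of the η3-allyl anti to palladium, so the new C3' stereocentre forms cis to the C6' oxygen (3'S) by double inversion.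

Step 4
Reactants: 4 (1S,4R)-4-hydroxy-4-(hydroxymethyl)-3,5,5-trimethylcyclohex-2-en-1-yl acetate
Product: 5 (1S,4R)-4-formyl-4-hydroxy-3,5,5-trimethylcyclohex-2-en-1-yl acetate
Conditions: SO3·pyridine, DMSO, Et3N, CH2Cl2, 0 °C
Reagents that add atoms: none
Why: Parikh–Doering oxidation converts only the primary alcohol, does not cleave the 1,2-diol, and leaves the tertiary alcohol, the allylic acetate and both stereocentres untouched.

Step 5
Reactants: 5 (1S,4R)-4-formyl-4-hydroxy-3,5,5-trimethylcyclohex-2-en-1-yl acetate; 6 triphenyl[3-(trimethylsilyl)prop-2-yn-1-yl]phosphonium bromide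
Product: 8 (1S,4R)-4-hydroxy-3,5,5-trimethyl-4-[(1E)-4-(trimethylsilyl)but-1-en-3-yn-1-yl]cyclohex-2-en-1-yl acetate, via propargylic ylide 7 (not isolated)
Conditions: 6, n-BuLi, THF, −78 °C; then 5, −78 °C→rt
Reagents that add atoms: none
Why: Wittig olefination with the semi-stabilised propargylic ylide, which is too weakly basic to deprotonate the tertiary alcohol or attack the acetate, should give mainly the E-enyne with this α-quaternary aldehyde, and any Z isomer is removed by chromatography.

Step 6
Reactants: 8 (1S,4R)-4-hydroxy-3,5,5-trimethyl-4-[(1E)-4-(trimethylsilyl)but-1-en-3-yn-1-yl]cyclohex-2-en-1-yl acetate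
Product: 9 (1R,4S)-1-[(1E)-but-1-en-3-yn-1-yl]-2,6,6-trimethylcyclohex-2-ene-1,4-diol
Conditions: K2CO3 (cat.), MeOH, rt
Reagents that add atoms: none
Why: Base-catalysed methanolysis (transesterification plus protiodesilylation of the alkynylsilane) frees the secondary alcohol and the terminal alkyne in one operation without touching a stereocentre.

Step 7
Reactants: 10 (2E,4E,6E)-2,7-dimethylocta-2,4,6-trienedial
Product: 11 (2E,4E,6E,8E)-9-iodo-2,7-dimethylnona-2,4,6,8-tetraenal
Conditions: CHI3 (limiting), CrCl2, 10 in excess (recovered), THF–dioxane, 0 °C→rt, dark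
Reagents that add atoms: iodoform IC(I)I
Why: Takai iodoolefination, run with the symmetric dialdehyde in excess so that only one formyl group reacts, gives the E-iodoalkene C11'=C12' through the gem-dichromium adduct, and its geometric purity can be secured on this small compound.

Step 8
Reactants: 12 (4R,6R)-4-hydroxy-2,2,6-trimethylcyclohexan-1-one (actinol)
Product: 13 (4R,6R)-4-[(tert-butyldimethylsilyl)oxy]-2,2,6-trimethylcyclohexan-1-one
Conditions: TBSCl, imidazole, DMF, rt
Reagents that add atoms: tert-butyldimethylsilyl chloride CC(C)(C)[Si](C)(C)Cl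
Why: Standard silylation of the secondary alcohol masks the only acidic proton before enolate chemistry and keeps the C3 stereocentre of the chiral-pool ketone.

Step 9
Reactants: 13 (4R,6R)-4-[(tert-butyldimethylsilyl)oxy]-2,2,6-trimethylcyclohexan-1-one
Product: 15 (4R)-4-[(tert-butyldimethylsilyl)oxy]-2,6,6-trimethylcyclohex-1-en-1-yl trifluoromethanesulfonate, via lithium enolate 14 (not isolated)
Conditions: LDA, THF, −78 °C; PhNTf2, −78 °C→rt
Reagents that add atoms: N-phenylbis(trifluoromethanesulfonimide) O=S(=O)(N(c1ccccc1)S(=O)(=O)C(F)(F)F)C(F)(F)F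
Why: The ketone has a single enolisable position, so enolate O-triflation gives the tetrasubstituted enol triflate regiospecifically, erasing the methyl-bearing stereocentre on purpose and leaving the silyloxy stereocentre (γ to the carbonyl) untouched.

Step 10
Reactants: 15 (4R)-4-[(tert-butyldimethylsilyl)oxy]-2,6,6-trimethylcyclohex-1-en-1-yl trifluoromethanesulfonate; 16 (2E)-3-methylpent-2-en-4-yn-1-ol
Product: 17 (2E)-5-{(4R)-4-[(tert-butyldimethylsilyl)oxy]-2,6,6-trimethylcyclohex-1-en-1-yl}-3-methylpent-2-en-4-yn-1-ol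
Conditions: Pd(PPh3)4 (cat.), CuI (cat.), Et3N, DMF, rt
Reagents that add atoms: none
Why: Sonogashira coupling of the hindered enol triflate with the terminal alkyne forms C6–C7, tolerates the free allylic alcohol and carries the E geometry of C9=C10 over from the purchased enynol.

Step 11
Reactants: 17 (2E)-5-{(4R)-4-[(tert-butyldimethylsilyl)oxy]-2,6,6-trimethylcyclohex-1-en-1-yl}-3-methylpent-2-en-4-yn-1-ol
Product: 18 {[(1R)-4-[(3E)-5-bromo-3-methylpent-3-en-1-yn-1-yl]-3,5,5-trimethylcyclohex-3-en-1-yl]oxy}(tert-butyl)dimethylsilane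
Conditions: CBr4, PPh3, CH2Cl2, −20 °C
Reagents that add atoms: carbon tetrabromide BrC(Br)(Br)Br
Why: The Appel reaction replaces the primary allylic hydroxyl by bromide through a neutral SN2 pathway, which avoids an allyl cation and so keeps the 9E geometry and the silyl ether.

Step 12
Reactants: 18 {[(1R)-4-[(3E)-5-bromo-3-methylpent-3-en-1-yn-1-yl]-3,5,5-trimethylcyclohex-3-en-1-yl]oxy}(tert-butyl)dimethylsilane
Product: 19 tributyl[(2E)-5-{(4R)-4-[(tert-butyldimethylsilyl)oxy]-2,6,6-trimethylcyclohex-1-en-1-yl}-3-methylpent-2-en-4-yn-1-yl]phosphonium bromide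
Conditions: PBu3, EtOAc, rt
Reagents that add atoms: tributylphosphine CCCCP(CCCC)CCCC
Why: SN2 quaternisation of the nucleophilic trialkylphosphine by the primary allylic bromide occurs at room temperature without disturbing the alkene geometry.

Step 13
Reactants: 19 tributyl[(2E)-5-{(4R)-4-[(tert-butyldimethylsilyl)oxy]-2,6,6-trimethylcyclohex-1-en-1-yl}-3-methylpent-2-en-4-yn-1-yl]phosphonium bromide; 11 (2E,4E,6E,8E)-9-iodo-2,7-dimethylnona-2,4,6,8-tetraenal
Product: 21 tert-butyl({(1R)-4-[(3E,5E,7E,9E,11E,13E)-14-iodo-3,7,12-trimethyltetradeca-3,5,7,9,11,13-hexaen-1-yn-1-yl]-3,5,5-trimethylcyclohex-3-en-1-yl}oxy)dimethylsilane, via allylic ylide 20 (not isolated)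
Conditions: KOtBu, THF, −78 °C; then 11, −78→0 °C, dark
Reagents that add atoms: none
Why: Wittig olefination with an allylic trialkylphosphonium ylide, a class that is E-selective with enals, forms C11=C12, while low temperature and a short ylide lifetime protect the 9E geometry and the iodoalkene is inert.

Step 14
Reactants: 9 (1R,4S)-1-[(1E)-but-1-en-3-yn-1-yl]-2,6,6-trimethylcyclohex-2-ene-1,4-diol; 21 tert-butyl({(1R)-4-[(3E,5E,7E,9E,11E,13E)-14-iodo-3,7,12-trimethyltetradeca-3,5,7,9,11,13-hexaen-1-yn-1-yl]-3,5,5-trimethylcyclohex-3-en-1-yl}oxy)dimethylsilane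
Product: 23 (all-E,3R,3'S,6'R)-3-[(tert-butyldimethylsilyl)oxy]-7,8-didehydro-β,ε-carotene-3',6'-diol, via alkenylalane 22 (not isolated)
Conditions: 9, Me3Al (excess), Cp2ZrCl2 (cat.), ClCH2CH2Cl, 0→23 °C; volatiles removed in vacuo; then 21, ZnCl2 (cat.), Pd2(dba)3/P(2-furyl)3 (cat.), THF–DMF, 23 °C, dark; cold aq NaHCO3
Reagents that add atoms: trimethylaluminium C[Al](C)C
Why: Me3Al first turns both hydroxyls of 9 into dimethylaluminium alkoxides (masking in the flask), then the Zr–CH3/Al species adds CH3 and metal syn across the terminal alkyne, CH3 to internal C9' and Al to terminal C10', giving the (E)-alkenylalane 22. After excess Me3Al is stripped off, Al→Zn→Pd transmetalation meets the alkenylpalladium iodide formed by oxidative addition of 21, and reductive elimination forms C10'–C11' with retention at both sp2 carbons. The closest known reaction type is the tandem Zr-catalysed methylalumination/Pd–Zn-co-catalysed Negishi alkenyl–alkenyl coupling used for methyl-branched conjugated polyenes. No ring is closed and no stereocentre is created; the one new stereochemical element, the E geometry of C9'=C10', is fixed by the syn addition. The step needs regioselective metalation at the CH terminus, reaction of one alkyne only, and intact carbinols; these are secured because 9 has a single sterically biased terminal alkyne, the internal C7≡C8 alkyne of 21 enters only after carbometalation is over, and the O–Al bonds are poor leaving groups at this temperature. One flask therefore installs the C9' methyl branch and the trisubstituted alkene and joins C14 to C26 with all other double bonds preset.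

Step 15
Reactants: 23 (all-E,3R,3'S,6'R)-3-[(tert-butyldimethylsilyl)oxy]-7,8-didehydro-β,ε-carotene-3',6'-diol
Product: 24 (all-E,3R,3'S,6'R)-7,8-didehydro-β,ε-carotene-3,3',6'-triol (target)
Conditions: TBAF, THF, 0 °C→rt, dark
Reagents that add atoms: none
Why: Fluoride desilylation runs under basic, acid-free conditions, so the ionisable doubly allylic C6' alcohol, the polyene geometry and all three stereocentres should survive.

Compound list
1 | safranal | CC1=C(C=O)C(C)(C)CC=C1 | starting material
2 | (2,6,6-trimethylcyclohexa-1,3-dien-1-yl)methanol | CC1=C(CO)C(C)(C)CC=C1 | intermediate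
3 | [(1S,6S)-2,2,6-trimethyl-7-oxabicyclo[4.1.0]hept-4-en-1-yl]methanol | OC[C@]12O[C@@]1(C)C=CCC2(C)C | intermediate
4 | (1S,4R)-4-hydroxy-4-(hydroxymethyl)-3,5,5-trimethylcyclohex-2-en-1-yl acetate | CC1=C[C@@H](OC(C)=O)CC(C)(C)[C@]1(O)CO | intermediate
5 | (1S,4R)-4-formyl-4-hydroxy-3,5,5-trimethylcyclohex-2-en-1-yl acetate | CC1=C[C@@H](OC(C)=O)CC(C)(C)[C@]1(O)C=O | intermediate
6 | triphenyl[3-(trimethylsilyl)prop-2-yn-1-yl]phosphonium bromide | C[Si](C)(C)C#CC[P+](c1ccccc1)(c1ccccc1)c1ccccc1.[Br-] | starting material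
7 | triphenyl[3-(trimethylsilyl)prop-2-yn-1-ylidene]phosphorane | C[Si](C)(C)C#CC=P(c1ccccc1)(c1ccccc1)c1ccccc1 | intermediate
8 | (1S,4R)-4-hydroxy-3,5,5-trimethyl-4-[(1E)-4-(trimethylsilyl)but-1-en-3-yn-1-yl]cyclohex-2-en-1-yl acetate | CC1=C[C@@H](OC(C)=O)CC(C)(C)[C@]1(O)/C=C/C#C[Si](C)(C)C | intermediate
9 | (1R,4S)-1-[(1E)-but-1-en-3-yn-1-yl]-2,6,6-trimethylcyclohex-2-ene-1,4-diol | CC1=C[C@@H](O)CC(C)(C)[C@]1(O)/C=C/C#C | intermediate
10 | (2E,4E,6E)-2,7-dimethylocta-2,4,6-trienedial | O=C/C(C)=C/C=C/C=C(C)/C=O | starting material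
11 | (2E,4E,6E,8E)-9-iodo-2,7-dimethylnona-2,4,6,8-tetraenal | O=C/C(C)=C/C=C/C=C(C)/C=C/I | intermediate
12 | (4R,6R)-4-hydroxy-2,2,6-trimethylcyclohexan-1-one (actinol) | O=C1[C@H](C)C[C@@H](O)CC1(C)C | starting material
13 | (4R,6R)-4-[(tert-butyldimethylsilyl)oxy]-2,2,6-trimethylcyclohexan-1-one | O=C1[C@H](C)C[C@@H](O[Si](C)(C)C(C)(C)C)CC1(C)C | intermediate
14 | lithium (4R)-4-[(tert-butyldimethylsilyl)oxy]-2,6,6-trimethylcyclohex-1-en-1-olate | [Li]OC1=C(C)C[C@@H](O[Si](C)(C)C(C)(C)C)CC1(C)C | intermediate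
15 | (4R)-4-[(tert-butyldimethylsilyl)oxy]-2,6,6-trimethylcyclohex-1-en-1-yl trifluoromethanesulfonate | O=S(=O)(OC1=C(C)C[C@@H](O[Si](C)(C)C(C)(C)C)CC1(C)C)C(F)(F)F | intermediate
16 | (2E)-3-methylpent-2-en-4-yn-1-ol | C#C/C(C)=C/CO | starting material
17 | (2E)-5-{(4R)-4-[(tert-butyldimethylsilyl)oxy]-2,6,6-trimethylcyclohex-1-en-1-yl}-3-methylpent-2-en-4-yn-1-ol | OC/C=C(\C)C#CC1=C(C)C[C@@H](O[Si](C)(C)C(C)(C)C)CC1(C)C | intermediate
18 | {[(1R)-4-[(3E)-5-bromo-3-methylpent-3-en-1-yn-1-yl]-3,5,5-trimethylcyclohex-3-en-1-yl]oxy}(tert-butyl)dimethylsilane | BrC/C=C(\C)C#CC1=C(C)C[C@@H](O[Si](C)(C)C(C)(C)C)CC1(C)C | intermediate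
19 | C15 tributylphosphonium bromide (name as in step 12) | CCCC[P+](CCCC)(CCCC)C/C=C(\C)C#CC1=C(C)C[C@@H](O[Si](C)(C)C(C)(C)C)CC1(C)C.[Br-] | intermediate
20 | C15 allylic tributylphosphonium ylide derived from 19 | CCCCP(CCCC)(CCCC)=C/C=C(\C)C#CC1=C(C)C[C@@H](O[Si](C)(C)C(C)(C)C)CC1(C)C | intermediate
21 | C26 (all-E) hexaenynyl iodide (name as in step 13) | I/C=C/C(C)=C/C=C/C=C(C)/C=C/C=C(\C)C#CC1=C(C)C[C@@H](O[Si](C)(C)C(C)(C)C)CC1(C)C | intermediate
22 | (1E,3E)-dienyl(dimethyl)alane of 9 with CH3 at C9' and both oxygens as dimethylaluminium alkoxides | CC1=C[C@@H](O[Al](C)C)CC(C)(C)[C@]1(O[Al](C)C)/C=C/C(C)=C/[Al](C)C | intermediate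
23 | (all-E,3R,3'S,6'R)-3-[(tert-butyldimethylsilyl)oxy]-7,8-didehydro-β,ε-carotene-3',6'-diol | CC1=C[C@@H](O)CC(C)(C)[C@]1(O)/C=C/C(C)=C/C=C/C(C)=C/C=C/C=C(C)/C=C/C=C(\C)C#CC1=C(C)C[C@@H](O[Si](C)(C)C(C)(C)C)CC1(C)C | intermediate
24 | (all-E,3R,3'S,6'R)-7,8-didehydro-β,ε-carotene-3,3',6'-triol | CC1=C[C@@H](O)CC(C)(C)[C@]1(O)/C=C/C(C)=C/C=C/C(C)=C/C=C/C=C(C)/C=C/C=C(\C)C#CC1=C(C)C[C@@H](O)CC1(C)C | target

Total step count: 15. Longest linear sequence: 8 (steps 8–15; the branch of steps 1–6, 14, 15 is equally long).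

Steps most likely to fail

Step 14.
- What may go wrong: Lewis-acid-induced ionisation of the doubly allylic C6' aluminium alkoxide, before or more easily after it becomes conjugated with the long polyene. Methyl transfer to the iodide may compete, and the polyenyl iodide may degrade during a slow coupling.
- Fallback, from 5, rejoining at 23: Horner–Wadsworth–Emmons olefination of 5 uses two equivalents of the lithium anion of diethyl [(2E)-2-methyl-3-(tributylstannyl)prop-2-en-1-yl]phosphonate, the first equivalent being consumed by the tertiary hydroxyl. This would give the acetate-protected (1E,3E)-dienylstannane F1. Methanolysis (K2CO3, MeOH) would give the dienylstannane diol F2. Stille coupling of F2 with 21 (Pd2(dba)3, AsPh3, NMP, rt, dark) would form the same C10'–C11' bond under neutral, Lewis-acid-free conditions and give 23.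

Step 2.
- What may go wrong: titanium-promoted opening or rearrangement of the tertiary allylic oxirane during reaction or work-up, and insufficient facial discrimination on the tetrasubstituted dienol.

Step 13.
- What may go wrong: loss of the 9E geometry by bond rotation in the delocalised allylic ylide, and incomplete E selectivity at C11=C12.
- Fallback, from 17 and 11, rejoining at 21: this reverses the polarity so that the enyne half is never deprotonated. MnO2 oxidation of 17 gives the enynal F3. NaBH4 reduction of 11 gives the iodotetraenol F4. Appel bromination gives the iodotetraenyl bromide F5. Michaelis–Becker reaction with sodium diethyl phosphite at 0 °C gives the iodotetraenyl phosphonate F6. Horner–Wadsworth–Emmons olefination of F3 with the sodium anion of F6 (NaHMDS, THF, −78→0 °C) gives 21.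

Further compounds
F1 | step 14 | (1S,4R)-4-hydroxy-3,5,5-trimethyl-4-[(1E,3E)-3-methyl-4-(tributylstannyl)buta-1,3-dien-1-yl]cyclohex-2-en-1-yl acetate | CC1=C[C@@H](OC(C)=O)CC(C)(C)[C@]1(O)/C=C/C(C)=C/[Sn](CCCC)(CCCC)CCCC
F2 | step 14 | (1R,4S)-2,6,6-trimethyl-1-[(1E,3E)-3-methyl-4-(tributylstannyl)buta-1,3-dien-1-yl]cyclohex-2-ene-1,4-diol | CC1=C[C@@H](O)CC(C)(C)[C@]1(O)/C=C/C(C)=C/[Sn](CCCC)(CCCC)CCCC
F3 | step 13 | (2E)-5-{(4R)-4-[(tert-butyldimethylsilyl)oxy]-2,6,6-trimethylcyclohex-1-en-1-yl}-3-methylpent-2-en-4-ynal | O=C/C=C(\C)C#CC1=C(C)C[C@@H](O[Si](C)(C)C(C)(C)C)CC1(C)C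
F4 | step 13 | (2E,4E,6E,8E)-9-iodo-2,7-dimethylnona-2,4,6,8-tetraen-1-ol | OC/C(C)=C/C=C/C=C(C)/C=C/I
F5 | step 13 | (1E,3E,5E,7E)-9-bromo-1-iodo-3,8-dimethylnona-1,3,5,7-tetraene | BrC/C(C)=C/C=C/C=C(C)/C=C/I
F6 | step 13 | diethyl [(2E,4E,6E,8E)-9-iodo-2,7-dimethylnona-2,4,6,8-tetraen-1-yl]phosphonate | CCOP(=O)(OCC)C/C(C)=C/C=C/C=C(C)/C=C/I
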